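The easy mistake at this bench, I thought, was to read a slowing flask as a flask short of its charges.

common to all: starting material 0.050 M; free catalyst 1.1 mol%
- eta: reagent 1.3 equiv; second substrate 5 equiv; temperature 90 °C; the very flask that is asked about, followed so far
- epsilon: reagent 1.3 equiv; second substrate 5 equiv; temperature 75 °C; run made earlier
- flask: reagent 1.30 equiv; second substrate 5.00 equiv; temperature 90 °C; time 8.0 d

- eta (time / d: target / %): 0.500: 7.8; 1.04: 10.3; 1.67: 15.9; 3.00: 19.1; 6.00: 25.6
- epsilon (time / d: target / %): 1.04: 6.7; 2.00: 10.4; 4.00: 16.5; 6.00: 21.7; 12.0: 34.7

(standard deviation of a reading: 1 percentage point)

- grey: change nothing and wait 4.0 d more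
- green: at 8.0 d add reagent, 100 % of the amount charged, then wait 4.0 d
- amber: at 8.0 d take out 90 % of the target then present, then wait 4.0 d
- red: at 8.0 d add free catalyst, 100 % of the amount charged, then wait 4.0 d
- teal: at 8.0 d raise the temperature by 15 K, then wait 4.0 d

- removed target is counted in
- additions bring no volume worth counting

* target, in percent of the starting material first charged, at 8.0 d
* which option adds most target ("none" when 2 percentage points or less is all one gets) (grey / green / amber / red / teal / none)
* target present, with what was taken out counted in, in percent of the starting material first charged, after amber
* target present, with what was taken out counted in, in percent of the starting material first charged, after red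

I left this note for whoever took over flask eta. Its rate had gone from 0.156 /d of the charge over the first reading to 0.0217 /d between the last two, a ratio of 0.139. The zero of my scale was a catalyst that lasts: the rate then follows the starting material and reagent left, and at one reagent per target these allowed 0.597 of the starting rate at the last reading. Because the ratio read off the readings stood lower, I took the catalyst to be fading, at roughly 0.464 /d.

From this I reckoned the ration, 27.9 %: the target that one charge of free catalyst yields in flask eta before it fades, the total turnover number in fractions of the charge. I told my successor to expect 27.0 % at 8.0 d, and that waiting 4.0 d more would add about 0.77 percentage points. A fresh charge of catalyst would meet 0.578 of the starting rate, so I put its gain at 14 points, more than waiting. I wrote: add catalyst, and leave the target in.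

The forecast gave 29 % and chose amber, with 45 % after it and 41 % after red, on its own grounds: “That points to product inhibition”.

The flask gave 26.1 %; the best option was red, reaching 39.8 %, while amber reached 26.7 %.

    starting material + reagent + free catalyst → free catalyst + target (k = 350 /M²/h, Ea = 40.0 kJ/mol)
    second substrate + reagent + free catalyst → free catalyst + second product (k = 81.0 /M²/h, Ea = 60.0 kJ/mol)
    starting material + free catalyst ⇌ idle complex, settled at all times (K = 21.0 /M, ΔH = −56.0 kJ/mol)
    free catalyst → spent catalyst (k = 0.0320 /h, Ea = 130 kJ/mol)
    2 second substrate → homo dimer (k = 0.0770 /M/h, Ea = 91.0 kJ/mol)
    (constants at 90 °C)

In flask eta the half-life of starting material by the target step stretched from 7.2 d at 0.827 d to 170 d at 8.00 d, as the free catalyst share went from 37.7 % at 0.800 d to 1.98 % at 8.00 d, with 74 % of the starting material unused. Left to 80.0 d, flask eta reaches 26.8 %, against the ration of 27.9 %. Scaled by loading, with the other charges held, the ration gave 16.8 % for the neighbour charged with 0.66 mol% of free catalyst, which stood at 17.8 % after 8.00 d.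

Readings and results come from a simulation for substances that don't exist; the scatter is artificial.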